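**Retrosynthetic overview**
1. Target ⇐ removal of eight MOM groups and alcohol→ketone adjustment ⇐ Suzuki–Miyaura union of an 8-bromoflavone with a cyclohexenyl triflate, which fixes the ring double bond.
2. Cyclohexenyl triflate ⇐ methyl cuprate addition and enolate triflation of a 5-aryl-6-(silyloxybenzyl)cyclohex-2-enone (methyl centre set trans to the aryl group).
3. Key step: that cyclohexenone ⇐ one-carbon ring expansion (diazoalkane insertion with 1,2-alkyl shift, then desaturation) of a 2,3-trans-disubstituted cyclopentanone; the six-membered carbocycle is formed here.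
4. Cyclopentanone ⇐ rhodium/(S)-BINAP conjugate arylation of cyclopentenone plus aldol with a prenylated benzaldehyde; both aryl units come from resorcinol.
5. Bromoflavone ⇐ oxidative aldehyde C–H/alkyne annulation of a brominated salicylaldehyde with an aryl prenyl alkyne; ring order: cyclopentanone → cyclohexenone (expansion), pyranone separately, then union.

Abbreviations: MOM = methoxymethyl; TBS = tert-butyldimethylsilyl; Ar1 = 2,4-bis(methoxymethoxy)phenyl; Ar2 = 2,4-bis(methoxymethoxy)-3-(3-methylbut-2-en-1-yl)phenyl.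

Assumption: the carbinol carbon made in step 5 is carried as a mixture of epimers (drawn without a descriptor), because step 16 turns it into the ketone carbon.

**Step 1**
Reactants: 1 resorcinol
Product: 2 1,3-bis(methoxymethoxy)benzene
Conditions: NaH, MOMCl, DMF, 0 °C to rt
Reagents that add atoms: chloromethyl methyl ether (MOMCl), COCCl
Why: Double Williamson etherification of the phenoxides gives the bis-acetal, which survives the later basic and organometallic steps and directs ortho-metalation.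

**Step 2**
Reactants: 2 1,3-bis(methoxymethoxy)benzene
Product: 3 1-iodo-2,4-bis(methoxymethoxy)benzene
Conditions: NIS, MeCN, 0 °C to rt
Reagents that add atoms: N-iodosuccinimide, O=C1CCC(=O)N1I
Why: Electrophilic aromatic iodination occurs at C4, para to one acetal oxygen and ortho to the other, because C2 between the two acetals is sterically shielded.

**Step 3**
Reactants: 2 1,3-bis(methoxymethoxy)benzene; 4 1-bromo-3-methylbut-2-ene
Product: 6 1,3-bis(methoxymethoxy)-2-(3-methylbut-2-en-1-yl)benzene, via aryllithium 5 (not isolated)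
Conditions: n-BuLi, THF, 0 °C to rt; then CuI (10 mol%), 4, −78 °C to rt
Reagents that add atoms: none
Why: Directed ortho-metalation takes place at C2 between the two cooperating OMOM groups, and the aryllithium is allylated at the primary carbon of 4 under copper catalysis (SN2 allylation).

**Step 4**
Reactants: 6 1,3-bis(methoxymethoxy)-2-(3-methylbut-2-en-1-yl)benzene
Product: 8 2,4-bis(methoxymethoxy)-3-(3-methylbut-2-en-1-yl)benzaldehyde, via aryllithium 7 (not isolated)
Conditions: s-BuLi, TMEDA, THF, −78 °C; then DMF, −78 °C to rt; aq NH4Cl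
Reagents that add atoms: N,N-dimethylformamide, CN(C)C=O
Why: The second directed ortho-metalation can only occur ortho to one OMOM group (C4 and C6 are equivalent), and the aryllithium is formylated by DMF (Bouveault aldehyde synthesis).

**Step 5**
Reactants: 3 1-iodo-2,4-bis(methoxymethoxy)benzene; 9 cyclopent-2-en-1-one; 8 2,4-bis(methoxymethoxy)-3-(3-methylbut-2-en-1-yl)benzaldehyde
Product: 13 (2S,3S)-3-Ar1-2-[hydroxy(Ar2)methyl]cyclopentan-1-one, via aryllithium 10 (not isolated), via aryltitanium 11 (not isolated), via titanium enolate 12 (not isolated)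
Conditions: 3, t-BuLi (2 equiv), THF, −78 °C; ClTi(OiPr)3, −78 to 0 °C; then 9 (1.1 equiv), [Rh(OH)((S)-binap)]2 (1.5 mol%), THF, 20 °C; then 8, −78 to −20 °C; aq NH4Cl
Reagents that add atoms: none
Why: Rhodium/(S)-BINAP-catalysed 1,4-addition of the aryltitanium (Hayashi–Miyaura-type conjugate arylation) sets the (S) aryl-bearing centre by ligand-controlled facial selection, and the chiral titanium enolate then adds to aldehyde 8 on the face opposite the new aryl group (aldol addition), giving the 2,3-trans ketone.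

**Step 6**
Reactants: 13 (2S,3S)-3-Ar1-2-[hydroxy(Ar2)methyl]cyclopentan-1-one
Product: 14 (2S,3S)-3-Ar1-2-[(TBS-oxy)(Ar2)methyl]cyclopentan-1-one
Conditions: TBSOTf, 2,6-lutidine, CH2Cl2, −78 to 0 °C
Reagents that add atoms: tert-butyldimethylsilyl trifluoromethanesulfonate, CC(C)(C)[Si](C)(C)OS(=O)(=O)C(F)(F)F
Why: Silyl ether formation blocks retro-aldol and keeps the future aryl ketone at the alcohol level, so the ring ketone is not part of an acidic 1,3-dicarbonyl unit in steps 7 and 8.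

**Step 7**
Reactants: 14 (2S,3S)-3-Ar1-2-[(TBS-oxy)(Ar2)methyl]cyclopentan-1-one
Product: 16 (5S,6S)-5-Ar1-6-[(TBS-oxy)(Ar2)methyl]cyclohex-2-en-1-one, via enol silane 15 (not isolated)
Conditions: TMSCHN2, Sc(OTf)3 (10 mol%), toluene, −78 to 0 °C; then DMSO, Pd(OAc)2 (10 mol%), O2 (1 atm), 40 °C, same flask
Reagents that add atoms: (trimethylsilyl)diazomethane, C[Si](C)(C)C=[N+]=[N-]
Why: Proposed new method: single-flask ring-expanding desaturation of an unstrained, α-branched cyclopentanone, in which Sc(OTf)3 activates the ketone for addition of TMSCHN2, the diazonium betaine loses N2 with 1,2-shift of the unsubstituted C5 (the branched C2 is too hindered to migrate and keeps its configuration), 1,3-Brook shift of the α-silyl ketone gives enol silane 15 with its double bond toward the inserted carbon, and the Pd(OAc)2/O2 couple then removes the silyl group and a β-hydrogen (oxa-π-allylpalladium, β-hydride elimination) to give enone 16 without a new stereocentre; the closest known reaction types are the Lewis acid-catalysed diazoalkane homologation of strained cyclobutanones (Tiffeneau–Demjanov type) and the Saegusa–Ito oxidation of enol silanes, so far run as separate operations on isolated intermediates.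

**Step 8**
Reactants: 16 (5S,6S)-5-Ar1-6-[(TBS-oxy)(Ar2)methyl]cyclohex-2-en-1-one
Product: 18 (3S,5S,6S)-5-Ar1-6-[(TBS-oxy)(Ar2)methyl]-3-methylcyclohex-1-en-1-yl trifluoromethanesulfonate, via lithium enolate 17 (not isolated)
Conditions: Me2CuLi (from MeLi and CuI), Et2O/THF, −78 °C; then PhNTf2, −78 to 0 °C
Reagents that add atoms: methyllithium, [Li]C; N-phenylbis(trifluoromethanesulfonimide), FC(F)(F)S(=O)(=O)N(c1ccccc1)S(=O)(=O)C(F)(F)F
Why: Conjugate addition of the Gilman cuprate delivers methyl by axial attack anti to the C5 aryl group (3,5-trans, setting the methyl centre), and O-triflation of the regiodefined enolate fixes the double bond between C1 and C2, away from C6.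

**Step 9**
Reactants: 2 1,3-bis(methoxymethoxy)benzene
Product: 20 3,5-bis(methoxymethoxy)phenol, via arylboronate 19 (not isolated)
Conditions: B2pin2 (0.6 equiv), [Ir(cod)OMe]2 (1.5 mol%), dtbpy (3 mol%), THF, 80 °C; then aq H2O2, NaOH, 0 °C to rt
Reagents that add atoms: hydrogen peroxide, OO
Why: Iridium-catalysed C–H borylation is sterically controlled and reaches only C5, the one C–H without an ortho substituent, and oxidation of the C–B bond gives the phenol (borylation–oxidation).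

**Step 10**
Reactants: 20 3,5-bis(methoxymethoxy)phenol
Product: 21 2-hydroxy-4,6-bis(methoxymethoxy)benzaldehyde
Conditions: MgCl2, Et3N, (CH2O)n, MeCN, reflux
Reagents that add atoms: formaldehyde (as paraformaldehyde), C=O
Why: The magnesium phenoxide delivers formaldehyde only to the ortho position and a second formaldehyde oxidises the benzylic alkoxide (Casnati–Skattebøl ortho-formylation); the two ortho sites are equivalent.

**Step 11**
Reactants: 21 2-hydroxy-4,6-bis(methoxymethoxy)benzaldehyde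
Product: 22 3-bromo-2-hydroxy-4,6-bis(methoxymethoxy)benzaldehyde
Conditions: NBS, CH2Cl2, −20 to 0 °C
Reagents that add atoms: N-bromosuccinimide, O=C1CCC(=O)N1Br
Why: Electrophilic aromatic bromination goes to C3, ortho to the chelated phenol, as is usual for halogenation of 2-hydroxy-4,6-dialkoxyaryl carbonyl compounds.

**Step 12**
Reactants: 23 ethynyl(trimethyl)silane; 4 1-bromo-3-methylbut-2-ene
Product: 24 trimethyl(5-methylhex-4-en-1-yn-1-yl)silane
Conditions: CuI (10 mol%), K2CO3, Bu4NBr, DMF, rt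
Reagents that add atoms: none
Why: The copper acetylide formed under carbonate base is alkylated at the primary carbon of the allylic bromide (copper-mediated SN2 alkynyl–allyl coupling), giving the skipped enyne.

**Step 13**
Reactants: 3 1-iodo-2,4-bis(methoxymethoxy)benzene; 24 trimethyl(5-methylhex-4-en-1-yn-1-yl)silane
Product: 26 2,4-bis(methoxymethoxy)-1-(5-methylhex-4-en-1-yn-1-yl)benzene, via terminal alkyne 25 (not isolated)
Conditions: CsF, PdCl2(PPh3)2 (3 mol%), CuI (5 mol%), Et3N, wet DMF, 60 °C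
Reagents that add atoms: none
Why: Fluoride removes the silyl group in the flask and the terminal alkyne couples with the aryl iodide (sila-Sonogashira coupling).

**Step 14**
Reactants: 22 3-bromo-2-hydroxy-4,6-bis(methoxymethoxy)benzaldehyde; 26 2,4-bis(methoxymethoxy)-1-(5-methylhex-4-en-1-yn-1-yl)benzene
Product: 27 8-bromo-2-Ar1-5,7-bis(methoxymethoxy)-3-(3-methylbut-2-en-1-yl)-4H-chromen-4-one
Conditions: [RhCl(cod)]2 (2 mol%), 1,2,3,4-tetraphenylcyclopenta-1,3-diene (8 mol%), Cu(OAc)2·H2O (2.1 equiv), o-xylene, 120 °C, N2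
Reagents that add atoms: none
Why: Phenoxide-directed rhodation of the aldehyde C–H bond, alkyne insertion with the aryl-bearing carbon on rhodium and C–O reductive elimination (rhodium-catalysed oxidative aldehyde C–H/alkyne annulation) build the pyranone with the aryl at C2 and the prenyl at C3, the copper salt reoxidising the catalyst.

**Step 15**
Reactants: 18 (3S,5S,6S)-5-Ar1-6-[(TBS-oxy)(Ar2)methyl]-3-methylcyclohex-1-en-1-yl trifluoromethanesulfonate; 27 8-bromo-2-Ar1-5,7-bis(methoxymethoxy)-3-(3-methylbut-2-en-1-yl)-4H-chromen-4-one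
Product: 29 8-{(3S,5S,6R)-5-Ar1-6-[(TBS-oxy)(Ar2)methyl]-3-methylcyclohex-1-en-1-yl}-2-Ar1-5,7-bis(methoxymethoxy)-3-(3-methylbut-2-en-1-yl)-4H-chromen-4-one, via alkenylboronate 28 (not isolated)
Conditions: 18, B2pin2, PdCl2(dppf) (3 mol%), KOAc, dioxane, 80 °C; then 27, Pd(OAc)2 (5 mol%), SPhos (10 mol%), aq K3PO4, 80 °C
Reagents that add atoms: none
Why: Miyaura borylation of the alkenyl triflate followed by Suzuki–Miyaura coupling with the hindered aryl bromide under a bulky biarylphosphine joins the two halves without moving the double bond or touching the three stereocentres.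

**Step 16**
Reactants: 29 8-{(3S,5S,6R)-5-Ar1-6-[(TBS-oxy)(Ar2)methyl]-3-methylcyclohex-1-en-1-yl}-2-Ar1-5,7-bis(methoxymethoxy)-3-(3-methylbut-2-en-1-yl)-4H-chromen-4-one
Product: 31 8-[(3S,5S,6R)-5-Ar1-6-(Ar2-carbonyl)-3-methylcyclohex-1-en-1-yl]-2-Ar1-5,7-bis(methoxymethoxy)-3-(3-methylbut-2-en-1-yl)-4H-chromen-4-one, via alcohol 30 (not isolated)
Conditions: TBAF, THF, 0 °C to rt; solvent swap; Dess–Martin periodinane, NaHCO3, CH2Cl2, 0 °C to rt
Reagents that add atoms: none
Why: Fluoride cleaves the silyl ether and buffered Dess–Martin oxidation converts both carbinol epimers into the aryl ketone, whose α-centre stays in the thermodynamically preferred trans relation to the neighbouring aryl group.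

**Step 17**
Reactants: 31 8-[(3S,5S,6R)-5-Ar1-6-(Ar2-carbonyl)-3-methylcyclohex-1-en-1-yl]-2-Ar1-5,7-bis(methoxymethoxy)-3-(3-methylbut-2-en-1-yl)-4H-chromen-4-one
Product: 32 CNP0314407.1
Conditions: 3 M HCl, MeOH/THF, 45 °C
Reagents that add atoms: none
Why: Acid-catalysed transacetalisation to dimethoxymethane (acetal cleavage) removes all eight MOM groups under conditions mild enough for the prenyl groups and the β,γ-unsaturated ketone.

**Compound list**
1 | resorcinol (benzene-1,3-diol) | Oc1cccc(O)c1 | starting material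
2 | 1,3-bis(methoxymethoxy)benzene | COCOc1cccc(OCOC)c1 | intermediate
3 | 1-iodo-2,4-bis(methoxymethoxy)benzene | COCOc1ccc(I)c(OCOC)c1 | intermediate
4 | 1-bromo-3-methylbut-2-ene (prenyl bromide) | CC(C)=CCBr | starting material
5 | [2,6-bis(methoxymethoxy)phenyl]lithium | [Li]c1c(OCOC)cccc1OCOC | intermediate
6 | 1,3-bis(methoxymethoxy)-2-(3-methylbut-2-en-1-yl)benzene | COCOc1cccc(OCOC)c1CC=C(C)C | intermediate
7 | [2,4-bis(methoxymethoxy)-3-(3-methylbut-2-en-1-yl)phenyl]lithium | [Li]c1ccc(OCOC)c(CC=C(C)C)c1OCOC | intermediate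
8 | 2,4-bis(methoxymethoxy)-3-(3-methylbut-2-en-1-yl)benzaldehyde | O=Cc1ccc(OCOC)c(CC=C(C)C)c1OCOC | intermediate
9 | cyclopent-2-en-1-one | O=C1C=CCC1 | starting material
10 | [2,4-bis(methoxymethoxy)phenyl]lithium | [Li]c1ccc(OCOC)cc1OCOC | intermediate
11 | [2,4-bis(methoxymethoxy)phenyl]tri(propan-2-yloxy)titanium | CC(C)O[Ti](OC(C)C)(OC(C)C)c1ccc(OCOC)cc1OCOC | intermediate
12 | {[(3S)-3-[2,4-bis(methoxymethoxy)phenyl]cyclopent-1-en-1-yl]oxy}tri(propan-2-yloxy)titanium | CC(C)O[Ti](OC(C)C)(OC(C)C)OC1=C[C@@H](c2ccc(OCOC)cc2OCOC)CC1 | intermediate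
13 | (2S,3S)-3-[2,4-bis(methoxymethoxy)phenyl]-2-{hydroxy[2,4-bis(methoxymethoxy)-3-(3-methylbut-2-en-1-yl)phenyl]methyl}cyclopentan-1-one (both carbinol epimers) | OC(c1ccc(OCOC)c(CC=C(C)C)c1OCOC)[C@H]1C(=O)CC[C@@H]1c1ccc(OCOC)cc1OCOC | intermediate
14 | (2S,3S)-3-[2,4-bis(methoxymethoxy)phenyl]-2-{[tert-butyl(dimethyl)silyl]oxy[2,4-bis(methoxymethoxy)-3-(3-methylbut-2-en-1-yl)phenyl]methyl}cyclopentan-1-one | CC(C)(C)[Si](C)(C)OC(c1ccc(OCOC)c(CC=C(C)C)c1OCOC)[C@H]1C(=O)CC[C@@H]1c1ccc(OCOC)cc1OCOC | intermediate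
15 | {[(5S,6S)-5-[2,4-bis(methoxymethoxy)phenyl]-6-{[tert-butyl(dimethyl)silyl]oxy[2,4-bis(methoxymethoxy)-3-(3-methylbut-2-en-1-yl)phenyl]methyl}cyclohex-1-en-1-yl]oxy}trimethylsilane | CC(C)(C)[Si](C)(C)OC(c1ccc(OCOC)c(CC=C(C)C)c1OCOC)[C@H]1C(O[Si](C)(C)C)=CCC[C@@H]1c1ccc(OCOC)cc1OCOC | intermediate
16 | (5S,6S)-5-[2,4-bis(methoxymethoxy)phenyl]-6-{[tert-butyl(dimethyl)silyl]oxy[2,4-bis(methoxymethoxy)-3-(3-methylbut-2-en-1-yl)phenyl]methyl}cyclohex-2-en-1-one | CC(C)(C)[Si](C)(C)OC(c1ccc(OCOC)c(CC=C(C)C)c1OCOC)[C@H]1C(=O)C=CC[C@@H]1c1ccc(OCOC)cc1OCOC | intermediate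
17 | lithium (3S,5S,6S)-5-[2,4-bis(methoxymethoxy)phenyl]-6-{[tert-butyl(dimethyl)silyl]oxy[2,4-bis(methoxymethoxy)-3-(3-methylbut-2-en-1-yl)phenyl]methyl}-3-methylcyclohex-1-en-1-olate | CC(C)(C)[Si](C)(C)OC(c1ccc(OCOC)c(CC=C(C)C)c1OCOC)[C@H]1C(O[Li])=C[C@@H](C)C[C@@H]1c1ccc(OCOC)cc1OCOC | intermediate
18 | (3S,5S,6S)-5-[2,4-bis(methoxymethoxy)phenyl]-6-{[tert-butyl(dimethyl)silyl]oxy[2,4-bis(methoxymethoxy)-3-(3-methylbut-2-en-1-yl)phenyl]methyl}-3-methylcyclohex-1-en-1-yl trifluoromethanesulfonate | CC(C)(C)[Si](C)(C)OC(c1ccc(OCOC)c(CC=C(C)C)c1OCOC)[C@H]1C(OS(=O)(=O)C(F)(F)F)=C[C@@H](C)C[C@@H]1c1ccc(OCOC)cc1OCOC | intermediate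
19 | 2-[3,5-bis(methoxymethoxy)phenyl]-4,4,5,5-tetramethyl-1,3,2-dioxaborolane | COCOc1cc(OCOC)cc(B2OC(C)(C)C(C)(C)O2)c1 | intermediate
20 | 3,5-bis(methoxymethoxy)phenol | COCOc1cc(O)cc(OCOC)c1 | intermediate
21 | 2-hydroxy-4,6-bis(methoxymethoxy)benzaldehyde | O=Cc1c(O)cc(OCOC)cc1OCOC | intermediate
22 | 3-bromo-2-hydroxy-4,6-bis(methoxymethoxy)benzaldehyde | O=Cc1c(O)c(Br)c(OCOC)cc1OCOC | intermediate
23 | ethynyl(trimethyl)silane | C#C[Si](C)(C)C | starting material
24 | trimethyl(5-methylhex-4-en-1-yn-1-yl)silane | CC(C)=CCC#C[Si](C)(C)C | intermediate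
25 | 5-methylhex-4-en-1-yne | CC(C)=CCC#C | intermediate
26 | 2,4-bis(methoxymethoxy)-1-(5-methylhex-4-en-1-yn-1-yl)benzene | CC(C)=CCC#Cc1ccc(OCOC)cc1OCOC | intermediate
27 | 8-bromo-2-[2,4-bis(methoxymethoxy)phenyl]-5,7-bis(methoxymethoxy)-3-(3-methylbut-2-en-1-yl)-4H-chromen-4-one | CC(C)=CCc1c(-c2ccc(OCOC)cc2OCOC)oc2c(Br)c(OCOC)cc(OCOC)c2c1=O | intermediate
28 | 2-[(3S,5S,6R)-5-[2,4-bis(methoxymethoxy)phenyl]-6-{[tert-butyl(dimethyl)silyl]oxy[2,4-bis(methoxymethoxy)-3-(3-methylbut-2-en-1-yl)phenyl]methyl}-3-methylcyclohex-1-en-1-yl]-4,4,5,5-tetramethyl-1,3,2-dioxaborolane | CC(C)(C)[Si](C)(C)OC(c1ccc(OCOC)c(CC=C(C)C)c1OCOC)[C@H]1C(B2OC(C)(C)C(C)(C)O2)=C[C@@H](C)C[C@@H]1c1ccc(OCOC)cc1OCOC | intermediate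
29 | 8-[(3S,5S,6R)-5-[2,4-bis(methoxymethoxy)phenyl]-6-{[tert-butyl(dimethyl)silyl]oxy[2,4-bis(methoxymethoxy)-3-(3-methylbut-2-en-1-yl)phenyl]methyl}-3-methylcyclohex-1-en-1-yl]-2-[2,4-bis(methoxymethoxy)phenyl]-5,7-bis(methoxymethoxy)-3-(3-methylbut-2-en-1-yl)-4H-chromen-4-one | CC(C)(C)[Si](C)(C)OC(c1ccc(OCOC)c(CC=C(C)C)c1OCOC)[C@H]1C(c2c(OCOC)cc(OCOC)c3c(=O)c(CC=C(C)C)c(-c4ccc(OCOC)cc4OCOC)oc23)=C[C@@H](C)C[C@@H]1c1ccc(OCOC)cc1OCOC | intermediate
30 | 8-[(3S,5S,6R)-5-[2,4-bis(methoxymethoxy)phenyl]-6-{hydroxy[2,4-bis(methoxymethoxy)-3-(3-methylbut-2-en-1-yl)phenyl]methyl}-3-methylcyclohex-1-en-1-yl]-2-[2,4-bis(methoxymethoxy)phenyl]-5,7-bis(methoxymethoxy)-3-(3-methylbut-2-en-1-yl)-4H-chromen-4-one | OC(c1ccc(OCOC)c(CC=C(C)C)c1OCOC)[C@H]1C(c2c(OCOC)cc(OCOC)c3c(=O)c(CC=C(C)C)c(-c4ccc(OCOC)cc4OCOC)oc23)=C[C@@H](C)C[C@@H]1c1ccc(OCOC)cc1OCOC | intermediate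
31 | 8-[(3S,5S,6R)-6-[2,4-bis(methoxymethoxy)-3-(3-methylbut-2-en-1-yl)benzoyl]-5-[2,4-bis(methoxymethoxy)phenyl]-3-methylcyclohex-1-en-1-yl]-2-[2,4-bis(methoxymethoxy)phenyl]-5,7-bis(methoxymethoxy)-3-(3-methylbut-2-en-1-yl)-4H-chromen-4-one | CC(C)=CCc1c(OCOC)ccc(C(=O)[C@H]2C(c3c(OCOC)cc(OCOC)c4c(=O)c(CC=C(C)C)c(-c5ccc(OCOC)cc5OCOC)oc34)=C[C@@H](C)C[C@@H]2c2ccc(OCOC)cc2OCOC)c1OCOC | intermediate
32 | CNP0314407.1, 8-[(3S,5S,6R)-6-[2,4-dihydroxy-3-(3-methylbut-2-en-1-yl)benzoyl]-5-(2,4-dihydroxyphenyl)-3-methylcyclohex-1-en-1-yl]-2-(2,4-dihydroxyphenyl)-5,7-dihydroxy-3-(3-methylbut-2-en-1-yl)-4H-chromen-4-one | CC(C)=CCc1c(O)ccc(C(=O)[C@H]2C(c3c(O)cc(O)c4c(=O)c(CC=C(C)C)c(-c5ccc(O)cc5O)oc34)=C[C@@H](C)C[C@@H]2c2ccc(O)cc2O)c1O | target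

**Totals and risks**
Total step count: 17. Longest linear sequence: 10 steps (steps 1, 3, 4, 5, 6, 7, 8, 15, 16, 17).

The three steps most likely to fail:

Step 7 (the proposed new step). The hindered, unstrained ketone may homologate slowly, or the Lewis acid may ionise the electron-rich benzylic silyl ether. The fallback uses known chemistry, sets out from 14 and comes back at 16. Deprotonation of 14 with LiN(i-Pr)2 and trapping with TMSCl at −78 °C gives the kinetic trimethylsilyl enol ether on the unsubstituted side F1. Cyclopropanation with Et2Zn and CH2I2 gives the siloxycyclopropane F2. FeCl3 in DMF at 0 °C cleaves the internal cyclopropane bond by one-electron oxidation (Ito–Saegusa ring expansion) to the ring-expanded β-chloro ketone F3, and NaOAc in MeOH eliminates HCl to give 16. The ring is still enlarged by one carbon, but by radical fragmentation instead of diazoalkane insertion.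

Step 14. The copper oxidant at 120 °C may attack the aryl bromide or the MOM group next to the carbonyl, and the skipped enyne may isomerise. The fallback sets out from 22 and 26 and comes back at 27. Chelation-assisted hydroacylation of 26 by 22 with a monovalent rhodium catalyst ([RhCl(cod)]2, dppf, Na2CO3, toluene, 100 °C) puts the acyl group on the alkyl-bearing alkyne carbon and gives the (E)-α-prenyl-2'-hydroxychalcone F4. Base-induced oxa-Michael ring closure and dehydrogenation of the resulting flavanone with DDQ in dioxane then give 27.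

Step 15. The coupling joins a doubly ortho-substituted aryl bromide to an α-branched alkenylboronate, and the boronate may protodeboronate. The fallback sets out from 16 and comes back at 29. Addition of Me2CuLi to 16 with a proton quench gives the trans-methyl ketone F5. Condensation with TsNHNH2 in MeOH at 50 °C gives the tosylhydrazone F6. Barluenga coupling of F6 with 27 (Pd2(dba)3, XPhos, LiOt-Bu, dioxane, 100 °C) gives 29 by carbene migratory insertion and β-hydride elimination toward the unsubstituted CH2.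

**Further compounds**
F1 | step 7 | trimethylsilyl enol ether of 14 with the double bond between C1 and C5 (unsubstituted side) | CC(C)(C)[Si](C)(C)OC(c1ccc(OCOC)c(CC=C(C)C)c1OCOC)[C@H]1C(O[Si](C)(C)C)=CC[C@@H]1c1ccc(OCOC)cc1OCOC
F2 | step 7 | 1-(trimethylsilyloxy)bicyclo[3.1.0]hexane from cyclopropanation of F1 (ring-fusion centres not assigned) | CC(C)(C)[Si](C)(C)OC(c1ccc(OCOC)c(CC=C(C)C)c1OCOC)[C@H]1C2(O[Si](C)(C)C)CC2C[C@@H]1c1ccc(OCOC)cc1OCOC
F3 | step 7 | 3-chloro-5-Ar1-6-[(TBS-oxy)(Ar2)methyl]cyclohexan-1-one (chloride centre not assigned) | CC(C)(C)[Si](C)(C)OC(c1ccc(OCOC)c(CC=C(C)C)c1OCOC)[C@H]1C(=O)CC(Cl)C[C@@H]1c1ccc(OCOC)cc1OCOC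
F4 | step 14 | (E)-1-[3-bromo-2-hydroxy-4,6-bis(methoxymethoxy)phenyl]-2-{[2,4-bis(methoxymethoxy)phenyl]methylidene}-5-methylhex-4-en-1-one | O=C(c1c(O)c(Br)c(OCOC)cc1OCOC)/C(CC=C(C)C)=C/c1ccc(OCOC)cc1OCOC
F5 | step 15 | (2S,3S,5S)-3-Ar1-2-[(TBS-oxy)(Ar2)methyl]-5-methylcyclohexan-1-one | CC(C)(C)[Si](C)(C)OC(c1ccc(OCOC)c(CC=C(C)C)c1OCOC)[C@H]1C(=O)C[C@@H](C)C[C@@H]1c1ccc(OCOC)cc1OCOC
F6 | step 15 | 4-methylbenzenesulfonylhydrazone of F5 | CC(C)(C)[Si](C)(C)OC(c1ccc(OCOC)c(CC=C(C)C)c1OCOC)[C@H]1C(=NNS(=O)(=O)c2ccc(C)cc2)C[C@@H](C)C[C@@H]1c1ccc(OCOC)cc1OCOC
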